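The cyclohexanone ring is cut at C1–C2 and C3–C4. The feature used: the diaryl methine C4 sits on C4a, next to C8a, which carries the carbonyl carbon C1, so C1 and C4 are the exocyclic termini of a hydroxy-o-quinodimethane on the hydroquinone ring and C2–C3 is an acrylate. Light turns a 2-(naphthylmethyl)benzaldehyde into that dienol, and Ti(OiPr)2(TADDOLate) steers its [4+2] addition to methyl acrylate, which closes the ring, forms both bonds and fixes C4 in one operation. The precursor is 3-benzyloxy-6-methoxybenzaldehyde carrying the 4-benzyloxy-8-methoxy-1-naphthylmethyl group beside the formyl group; the oxygen on the other side of the aldehyde stays methyl so that the excited carbonyl meets no second benzylic hydrogen.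

Key step: step 8

Assumption: the TADDOL complex is taken in whichever antipode opens the dienol face that leads to the (1S,2S,4S) cycloadduct; nothing else changes with that choice.

Step 1
Reactants: 1 1,5-dimethoxynaphthalene
Product: 3 4,8-dimethoxynaphthalene-1-carbaldehyde, via aryl iminium chloride 2 (not isolated)
Conditions: POCl3, DMF, 0 → 90 °C; then H2O, 60 °C
Reagents that add atoms: N,N-dimethylformamide CN(C)C=O; water O
Why: Vilsmeier–Haack formylation; the two positions para to a methoxy group (C4 and C8) are equivalent by symmetry, so one aldehyde should form, and the formyl group deactivates the ring against a second attack.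

Step 2
Reactants: 3 4,8-dimethoxynaphthalene-1-carbaldehyde
Product: 4 4-hydroxy-8-methoxynaphthalene-1-carbaldehyde
Conditions: NaSEt (1.5 equiv), DMF, 100 °C; then 1 M HCl
Reagents that add atoms: none
Why: Nucleophilic O-demethylation by SN2 attack of thiolate on the methyl carbon; only the 4-methoxy group is para to the formyl group, so only its naphthoxide leaves as a vinylogous carboxylate, whereas the peri 8-methoxy group has no such conjugation and should stay.

Step 3
Reactants: 4 4-hydroxy-8-methoxynaphthalene-1-carbaldehyde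
Product: 5 4-(benzyloxy)-8-methoxynaphthalene-1-carbaldehyde
Conditions: BnBr, K2CO3, DMF, rt
Reagents that add atoms: benzyl bromide BrCc1ccccc1
Why: Williamson ether synthesis on an acidic naphthol, with no competing nucleophilic site in the molecule.

Step 4
Reactants: 6 3-bromo-4-methoxyphenol
Product: 7 4-(benzyloxy)-2-bromo-1-methoxybenzene
Conditions: BnBr, K2CO3, acetone, reflux
Reagents that add atoms: benzyl bromide BrCc1ccccc1
Why: Williamson ether synthesis of a simple phenol.

Step 5
Reactants: 7 4-(benzyloxy)-2-bromo-1-methoxybenzene (1.2 equiv); 5 4-(benzyloxy)-8-methoxynaphthalene-1-carbaldehyde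
Product: 9 [6-(benzyloxy)-2-bromo-3-methoxyphenyl][4-(benzyloxy)-8-methoxynaphthalen-1-yl]methanol (racemic), via aryllithium 8 (not isolated)
Conditions: LDA (1.15 equiv), THF, −78 °C, 1 h; then 5, −78 °C; aq. NH4Cl
Reagents that add atoms: none
Why: Directed ortho-lithiation at the ring C–H flanked by bromine and the benzyloxy oxygen (the most acidic one), followed by 1,2-addition of the aryllithium to the aldehyde; at −78 °C the 2-bromoaryllithium should neither lose LiBr nor attack the benzyl ethers, and the carbinol centre is removed in the next step, so its configuration does not matter.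

Step 6
Reactants: 9 [6-(benzyloxy)-2-bromo-3-methoxyphenyl][4-(benzyloxy)-8-methoxynaphthalen-1-yl]methanol
Product: 10 1-(benzyloxy)-4-{[6-(benzyloxy)-2-bromo-3-methoxyphenyl]methyl}-5-methoxynaphthalene
Conditions: Et3SiH (3 equiv), CF3CO2H (5 equiv), CH2Cl2, 0 °C
Reagents that add atoms: none
Why: Ionic hydrogenation; the carbinol ionises to a diarylmethyl cation stabilised by the 4-alkoxynaphthyl ring and takes hydride from the silane, while the aryl bromide and the benzyl ethers are inert under these conditions.

Step 7
Reactants: 10 1-(benzyloxy)-4-{[6-(benzyloxy)-2-bromo-3-methoxyphenyl]methyl}-5-methoxynaphthalene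
Product: 12 3-(benzyloxy)-2-{[4-(benzyloxy)-8-methoxynaphthalen-1-yl]methyl}-6-methoxybenzaldehyde, via aryllithium 11 (not isolated)
Conditions: n-BuLi (1.1 equiv), THF, −78 °C, 15 min; then DMF, −78 → 0 °C; aq. NH4Cl
Reagents that add atoms: N,N-dimethylformamide CN(C)C=O
Why: Bromine–lithium exchange followed by formylation with DMF (Bouveault aldehyde synthesis); at −78 °C the exchange is far faster than deprotonation of the diarylmethane CH2 or of the benzyl ethers.

Step 8
Reactants: 12 3-(benzyloxy)-2-{[4-(benzyloxy)-8-methoxynaphthalen-1-yl]methyl}-6-methoxybenzaldehyde; 13 methyl acrylate (5 equiv)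
Product: 15 methyl (1S,2S,4S)-5-(benzyloxy)-4-[4-(benzyloxy)-8-methoxynaphthalen-1-yl]-1-hydroxy-8-methoxy-1,2,3,4-tetrahydronaphthalene-2-carboxylate (all-cis), via hydroxy-o-quinodimethane 14 (not isolated)
Conditions: Ti(OiPr)4 (2 equiv), TADDOL (2.2 equiv, the antipode that furnishes (1S,2S,4S)-15), PhMe, rt, 1 h; then 12, 13, degassed, hν (366 nm), rt; aq. potassium sodium tartrate
Reagents that add atoms: none
Why: Excitation of the aldehyde (n,π*) is followed by 1,5-hydrogen transfer from the doubly benzylic CH2, and the biradical relaxes to the hydroxy-o-quinodimethane 14, which titanium holds as a dienolate chelated by the neighbouring methoxy oxygen (the later C8–OMe). The closest known chemistry is the photoenolisation/Diels–Alder reaction of 2-alkyl- and 2-benzylbenzaldehydes with acrylates, including its enantioselective form mediated by Ti(OiPr)4 and TADDOL. The six-membered carbocycle C1–C2–C3–C4–C4a–C8a is closed by an intermolecular [4+2] cycloaddition, suprafacial on both partners, that forms C1–C2 and C3–C4 and restores the benzene ring. C1 and C2 are set by the endo approach of the ester, which ends cis to the C1 oxygen, and their absolute sense by the TADDOLate, which binds dienolate oxygen and acrylate carbonyl at one titanium centre and leaves one diene face open; C4 follows from suprafacial addition to a dienol whose naphthyl group points outward. The step needs regioselectivity (ester at C2) and a single dienol geometry: the oxygen donor makes the naphthyl-bearing terminus the nucleophilic end and the titanium bridge brings the ester carbon next to C1, while the hydroxyl-inward dienol reketonises by 1,5-hydrogen shift and the naphthyl-inward form is disfavoured by its clash with the dienol C–H inside the locked s-cis diene.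

Step 9
Reactants: 15 methyl (1S,2S,4S)-5-(benzyloxy)-4-[4-(benzyloxy)-8-methoxynaphthalen-1-yl]-1-hydroxy-8-methoxy-1,2,3,4-tetrahydronaphthalene-2-carboxylate
Product: 16 methyl (4S)-5-(benzyloxy)-4-[4-(benzyloxy)-8-methoxynaphthalen-1-yl]-8-methoxy-1-oxo-1,2,3,4-tetrahydronaphthalene-2-carboxylate (C2 epimers and enol in equilibrium)
Conditions: Dess–Martin periodinane, pyridine, CH2Cl2, 0 °C → rt
Reagents that add atoms: none
Why: Dess–Martin oxidation of the secondary benzylic alcohol under buffered, non-basic conditions should give the β-keto ester without β-elimination; C2 becomes epimerisable but is cleared in the next step, and C4 is not enolisable.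

Step 10
Reactants: 16 methyl (4S)-5-(benzyloxy)-4-[4-(benzyloxy)-8-methoxynaphthalen-1-yl]-8-methoxy-1-oxo-1,2,3,4-tetrahydronaphthalene-2-carboxylate
Product: 18 (4S)-5-(benzyloxy)-4-[4-(benzyloxy)-8-methoxynaphthalen-1-yl]-8-methoxy-3,4-dihydronaphthalen-1(2H)-one, via lithium β-keto carboxylate 17 (not isolated)
Conditions: LiCl (3 equiv), H2O (3 equiv), DMSO, 130 °C
Reagents that add atoms: none
Why: Krapcho dealkoxycarbonylation; chloride removes the ester methyl by SN2 attack, the β-keto carboxylate loses CO2 and the enolate is protonated by water, while C4, which is not α to the carbonyl, keeps its configuration.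

Step 11
Reactants: 18 (4S)-5-(benzyloxy)-4-[4-(benzyloxy)-8-methoxynaphthalen-1-yl]-8-methoxy-3,4-dihydronaphthalen-1(2H)-one
Product: 19 (4S)-5,8-dihydroxy-4-(4-hydroxy-8-methoxynaphthalen-1-yl)-3,4-dihydronaphthalen-1(2H)-one
Conditions: BCl3 (8 equiv), C6HMe5 (6 equiv), CH2Cl2, −78 → 0 °C; then H2O
Reagents that add atoms: none
Why: Lewis-acid ether cleavage; BCl3 removes both benzyl groups as benzyl cations, which pentamethylbenzene traps, and cleaves the C8 methyl ether because it chelates boron together with the C1 carbonyl, whereas the unchelated naphthyl methyl ether should survive at or below 0 °C and no bond to C4 is touched.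

Compound list
1 | 1,5-dimethoxynaphthalene | COc1cccc2c(OC)cccc12 | starting material
2 | [(4,8-dimethoxynaphthalen-1-yl)methylidene]dimethylazanium chloride | COc1cccc2c(OC)ccc(C=[N+](C)C)c12.[Cl-] | intermediate
3 | 4,8-dimethoxynaphthalene-1-carbaldehyde | COc1cccc2c(OC)ccc(C=O)c12 | intermediate
4 | 4-hydroxy-8-methoxynaphthalene-1-carbaldehyde | COc1cccc2c(O)ccc(C=O)c12 | intermediate
5 | 4-(benzyloxy)-8-methoxynaphthalene-1-carbaldehyde | COc1cccc2c(OCc3ccccc3)ccc(C=O)c12 | intermediate
6 | 3-bromo-4-methoxyphenol | COc1ccc(O)cc1Br | starting material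
7 | 4-(benzyloxy)-2-bromo-1-methoxybenzene | COc1ccc(OCc2ccccc2)cc1Br | intermediate
8 | [6-(benzyloxy)-2-bromo-3-methoxyphenyl]lithium | COc1ccc(OCc2ccccc2)c([Li])c1Br | intermediate
9 | [6-(benzyloxy)-2-bromo-3-methoxyphenyl][4-(benzyloxy)-8-methoxynaphthalen-1-yl]methanol (racemic) | COc1ccc(OCc2ccccc2)c(C(O)c2ccc(OCc3ccccc3)c3cccc(OC)c23)c1Br | intermediate
10 | 1-(benzyloxy)-4-{[6-(benzyloxy)-2-bromo-3-methoxyphenyl]methyl}-5-methoxynaphthalene | COc1ccc(OCc2ccccc2)c(Cc2ccc(OCc3ccccc3)c3cccc(OC)c23)c1Br | intermediate
11 | [3-(benzyloxy)-2-{[4-(benzyloxy)-8-methoxynaphthalen-1-yl]methyl}-6-methoxyphenyl]lithium | COc1ccc(OCc2ccccc2)c(Cc2ccc(OCc3ccccc3)c3cccc(OC)c23)c1[Li] | intermediate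
12 | 3-(benzyloxy)-2-{[4-(benzyloxy)-8-methoxynaphthalen-1-yl]methyl}-6-methoxybenzaldehyde | COc1ccc(OCc2ccccc2)c(Cc2ccc(OCc3ccccc3)c3cccc(OC)c23)c1C=O | intermediate
13 | methyl acrylate (methyl prop-2-enoate) | C=CC(=O)OC | starting material
14 | {3-(benzyloxy)-2-[(4-(benzyloxy)-8-methoxynaphthalen-1-yl)methylidene]-6-methoxycyclohexa-3,5-dien-1-ylidene}methanol, (Z,Z), hydroxyl and naphthyl both outward (titanium-bound in the flask) | O/C=C1\C(OC)=CC=C(OCc2ccccc2)/C1=C\c1ccc(OCc2ccccc2)c2cccc(OC)c12 | intermediate
15 | methyl (1S,2S,4S)-5-(benzyloxy)-4-[4-(benzyloxy)-8-methoxynaphthalen-1-yl]-1-hydroxy-8-methoxy-1,2,3,4-tetrahydronaphthalene-2-carboxylate | COc1cccc2c(OCc5ccccc5)ccc([C@@H]3C[C@H](C(=O)OC)[C@H](O)c4c(OC)ccc(OCc6ccccc6)c43)c12 | intermediate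
16 | methyl (4S)-5-(benzyloxy)-4-[4-(benzyloxy)-8-methoxynaphthalen-1-yl]-8-methoxy-1-oxo-1,2,3,4-tetrahydronaphthalene-2-carboxylate (C2 not defined) | COc1cccc2c(OCc5ccccc5)ccc([C@@H]3CC(C(=O)OC)C(=O)c4c(OC)ccc(OCc6ccccc6)c43)c12 | intermediate
17 | lithium (4S)-5-(benzyloxy)-4-[4-(benzyloxy)-8-methoxynaphthalen-1-yl]-8-methoxy-1-oxo-1,2,3,4-tetrahydronaphthalene-2-carboxylate (C2 not defined) | COc1cccc2c(OCc5ccccc5)ccc([C@@H]3CC(C(=O)[O-])C(=O)c4c(OC)ccc(OCc6ccccc6)c43)c12.[Li+] | intermediate
18 | (4S)-5-(benzyloxy)-4-[4-(benzyloxy)-8-methoxynaphthalen-1-yl]-8-methoxy-3,4-dihydronaphthalen-1(2H)-one | COc1cccc2c(OCc5ccccc5)ccc([C@@H]3CCC(=O)c4c(OC)ccc(OCc6ccccc6)c43)c12 | intermediate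
19 | (4S)-5,8-dihydroxy-4-(4-hydroxy-8-methoxynaphthalen-1-yl)-3,4-dihydronaphthalen-1(2H)-one | COc1cccc2c(O)ccc([C@@H]3CCC(=O)c4c(O)ccc(O)c43)c12 | target

Total step count: 11. Longest linear sequence: 10 steps (steps 1–3 and 5–11).

Steps most likely to fail

Step 8. The process at risk is poor enantiofacial selection, because a simple acrylate binds the titanium centre through one carbonyl only; incomplete outward placement of the naphthyl group would add to it. The fallback sets out from 12 and comes back at 18, and it moves face selection from the metal to a covalently bound auxiliary. Irradiation (366 nm, PhMe) of 12 with achiral Ti(OiPr)4 and the acrylate of commercial pantolactone, in the enantiomer that favours the (1S,2S,4S) series, should give diastereomeric all-cis adducts that can be separated on silica. The one of the wanted series is 4,4-dimethyl-2-oxooxolan-3-yl (1S,2S,4S)-5-(benzyloxy)-4-[4-(benzyloxy)-8-methoxynaphthalen-1-yl]-1-hydroxy-8-methoxy-1,2,3,4-tetrahydronaphthalene-2-carboxylate F1. Dess–Martin oxidation would give the β-keto ester 4,4-dimethyl-2-oxooxolan-3-yl (4S)-5-(benzyloxy)-4-[4-(benzyloxy)-8-methoxynaphthalen-1-yl]-8-methoxy-1-oxo-1,2,3,4-tetrahydronaphthalene-2-carboxylate F2. Aqueous LiOH in THF, then acidification with AcOH and gentle warming, would hydrolyse the ester and decarboxylate the β-keto acid to give 18.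

Step 11. The process at risk is unselective dealkylation: loss of the naphthyl methyl ether on warming, or C-benzylation of the freed naphthol by benzyl cations that escape the scavenger. The fallback sets out from 18 and comes back at 19, and it cleaves the two kinds of ether by different mechanisms in two operations. Hydrogenolysis (H2, Pd/C, EtOAc, rt, stopped after the uptake of two equivalents) removes both benzyl groups without any cation and should give (4S)-5-hydroxy-4-(4-hydroxy-8-methoxynaphthalen-1-yl)-8-methoxy-3,4-dihydronaphthalen-1(2H)-one F6. MgI2·OEt2 in toluene at 60 °C then cleaves only the methyl ether that chelates magnesium together with the C1 carbonyl, giving 19.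

Step 2. The process at risk is loss of site selectivity between the two methyl ethers, or thiolate addition to the formyl group at the temperature needed. The fallback sets out from 1 and comes back at 5; the site is chosen by a free hydroxyl in an electrophilic substitution instead of by the formyl group in a nucleophilic dealkylation. Mono-demethylation of symmetrical 1 (NaSEt, 1 equiv, DMF, 120 °C; the naphthoxide formed resists a second cleavage) gives 5-methoxynaphthalen-1-ol F3. NBS in MeCN at −20 °C should brominate para to the hydroxyl, the stronger donor, to give 4-bromo-5-methoxynaphthalen-1-ol F4. Benzylation (BnBr, K2CO3, DMF) gives 1-(benzyloxy)-4-bromo-5-methoxynaphthalene F5, and bromine–lithium exchange (n-BuLi, THF, −78 °C) followed by DMF gives 5.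

Further compounds
F1 | step 8 | 4,4-dimethyl-2-oxooxolan-3-yl (1S,2S,4S)-5-(benzyloxy)-4-[4-(benzyloxy)-8-methoxynaphthalen-1-yl]-1-hydroxy-8-methoxy-1,2,3,4-tetrahydronaphthalene-2-carboxylate (hand of pantolactone not drawn here or in F2) | COc1cccc2c(OCc5ccccc5)ccc([C@@H]3C[C@H](C(=O)OC7C(=O)OCC7(C)C)[C@H](O)c4c(OC)ccc(OCc6ccccc6)c43)c12
F2 | step 8 | 4,4-dimethyl-2-oxooxolan-3-yl (4S)-5-(benzyloxy)-4-[4-(benzyloxy)-8-methoxynaphthalen-1-yl]-8-methoxy-1-oxo-1,2,3,4-tetrahydronaphthalene-2-carboxylate (C2 not defined) | COc1cccc2c(OCc5ccccc5)ccc([C@@H]3CC(C(=O)OC7C(=O)OCC7(C)C)C(=O)c4c(OC)ccc(OCc6ccccc6)c43)c12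
F3 | step 2 | 5-methoxynaphthalen-1-ol | COc1cccc2c(O)cccc12
F4 | step 2 | 4-bromo-5-methoxynaphthalen-1-ol | COc1cccc2c(O)ccc(Br)c12
F5 | step 2 | 1-(benzyloxy)-4-bromo-5-methoxynaphthalene | COc1cccc2c(OCc3ccccc3)ccc(Br)c12
F6 | step 11 | (4S)-5-hydroxy-4-(4-hydroxy-8-methoxynaphthalen-1-yl)-8-methoxy-3,4-dihydronaphthalen-1(2H)-one | COc1cccc2c(O)ccc([C@@H]3CCC(=O)c4c(OC)ccc(O)c43)c12
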